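(The constants used here are made up.)

A catalyst going round a steady cycle cannot pile up in a form that it leaves, counting net departures, faster than the others, so in this flask I looked at the net exit of each form.

    partner + free catalyst → catalyst intermediate A (k1 = 18.6 /M/s)
    starting material + catalyst intermediate A ⇌ catalyst intermediate B (K2 = 5.1 /M, k2 = 674 /M/s)
    catalyst intermediate B → free catalyst + target (k3 = 2.83 /s)
    gas ⇌ partner, rate k4*(csat - [partner]) (k4 = 0.0327 /s, csat = 120 mM)
    solid substrate ⇌ starting material, rate k5*(cs5 - [starting material]) while solid is left; crystals form when [starting material] > cs5 (cs5 = 35 mM, k5 = 0.00895 /s)

solid substrate 0.20 M; gas 120 mM (held); free catalyst 0.5 mol%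

1. the form that holds most of the catalyst when 20% of the solid substrate are converted (what has only dissolved counts as not reacted) (catalyst intermediate A / catalyst intermediate B / free catalyst)
2. its share of the catalyst then

**Bench rule.** The usual rule puts the resting state in front of the step with the smallest forward rate per unit of catalyst form. With partner at its saturation value, free catalyst leaves at 2.23 /s, catalyst intermediate B goes on at 2.83 /s, and catalyst intermediate A leaves at 23.6 /s even with starting material at its solubility. Free catalyst therefore has the slowest forward exit, and the rule names it.

**Its border.** The rule ignores what becomes of catalyst intermediate B, which falls back at 132 /s, far faster than it goes on. Dividing the going-on constant by the sum of both gave 2.10% as the pass fraction, the fraction of catalyst intermediate B that goes on to target instead of falling back. Multiplied by this fraction, the exit of catalyst intermediate A at solubility is 0.495 /s, which is 0.222 of the exit of free catalyst, so the rule fails here.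

**My reckoning.** I took the 1.00 mM of catalyst to sit as catalyst intermediate A and balanced dissolving against consumption, which put starting material at 13.6 mM. The net exit of catalyst intermediate A is then 0.192 /s, and I kept partner at its saturation value for the exit of free catalyst. Since shares go as inverse exits, I committed to catalyst intermediate A at 86.7%.

**The forecast.** It named catalyst intermediate A at 85%, a little below my figure, on the grounds that “step 2 reverses quickly and its net forward flow is weak at such low starting material”.

**The result.** After 4.48 min the flask held 85.3% of its catalyst as catalyst intermediate A and made target at 0.179 mM/s. With a pass fraction of 2.10%, each target cost about 47.6 entries into catalyst intermediate B, and this falling back costs rate. In the run without it, the pass fraction becomes one, yet the rate rose just 1.72 times, to 0.308 mM/s. That lies just under 0.313 mM/s, the rate of dissolving into a solution free of starting material.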